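## Retrosynthetic overview

1. Target ⇐ Mislow–Evans 1,3-transposition of a C2 phenyl sulfide into the (4R)-2E-allylic alcohol; C10 acetate ⇐ C10 silyl ether.
2. 13-membered ring ⇐ 14-membered cembranoid 10-siloxy-11,12-epoxide, by stereospecific shift of C10 from C11 to C12 (epoxide semipinacol ring contraction; second ring-forming event).
3. 14-membered ring ⇐ acyclic geranylgeranyl-type sulfide, by tail-to-head C1–C2 closure (the bond the cembrane cyclase makes): α-thio allyl anion onto the (R)-terminal epoxide (first ring-forming event; sets C1).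
4. Acyclic C20 chain ⇐ two geraniol-derived C10 units joined at C9–C10 by α-selective allylbarium addition to a bis-epoxy aldehyde; Sharpless and Shi epoxides carry all absolute stereochemistry.
5. Ring order: 14-membered carbocycle first, then contraction to the 13-membered ring.

Convention (one line): locants C1–C15 are cembrane locants (C1 = ring CH carrying the isopropyl group, C4/C8/C12 = methyl-bearing carbons, C15 = isopropyl CH; after contraction C11 is the formyl carbon, named as 10(11→12)-abeo-cembrane).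

## Route

Step 1
Reactants: 1 geraniol
Product: 2 geranyl tert-butyldimethylsilyl ether
Conditions: TBSCl, imidazole, DMF, rt
Reagents that add atoms: tert-butyldimethylsilyl chloride CC(C)(C)[Si](C)(C)Cl
Why: Standard imidazole-promoted O-silylation masks the primary allylic alcohol with a group that survives SeO2, activated barium and the later epoxide chemistry; no stereocentre is formed.

Step 2
Reactants: 2 geranyl tert-butyldimethylsilyl ether
Product: 3 (2E,6E)-8-[(tert-butyldimethylsilyl)oxy]-2,6-dimethylocta-2,6-dien-1-ol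
Conditions: SeO2 (cat.), t-BuOOH, salicylic acid (cat.), CH2Cl2, 0 °C to rt
Reagents that add atoms: tert-butyl hydroperoxide CC(C)(C)OO
Why: Sharpless–Umbreit allylic oxidation (ene reaction then [2,3] shift) attacks only the electron-rich terminal olefin at its (E)-methyl group, giving the E-allylic alcohol that becomes C9.

Step 3
Reactants: 3 (2E,6E)-8-[(tert-butyldimethylsilyl)oxy]-2,6-dimethylocta-2,6-dien-1-ol
Product: 4 tert-butyl{[(2E,6E)-8-chloro-3,7-dimethylocta-2,6-dien-1-yl]oxy}dimethylsilane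
Conditions: PPh3, hexachloroacetone, CH2Cl2, −40 to 0 °C
Reagents that add atoms: hexachloroacetone ClC(Cl)(Cl)C(=O)C(Cl)(Cl)Cl
Why: Appel-type chlorination (Magid conditions) converts the primary allylic alcohol to the chloride by SN2 without allylic transposition or loss of E geometry.

Step 4
Reactants: 1 geraniol
Product: 5 [(2S,3S)-3-methyl-3-(4-methylpent-3-en-1-yl)oxiran-2-yl]methanol
Conditions: Ti(OiPr)4 (5 mol%), L-(+)-diethyl tartrate (7 mol%), t-BuOOH, 4 Å MS, CH2Cl2, −20 °C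
Reagents that add atoms: tert-butyl hydroperoxide CC(C)(C)OO
Why: Sharpless asymmetric epoxidation with L-(+)-tartrate gives the (2S,3S)-epoxide, which fixes C11 and C12 (both S) in >95% ee.

Step 5
Reactants: 5 [(2S,3S)-3-methyl-3-(4-methylpent-3-en-1-yl)oxiran-2-yl]methanol
Product: 6 [(2S,3S)-3-{2-[(2R)-3,3-dimethyloxiran-2-yl]ethyl}-3-methyloxiran-2-yl]methanol
Conditions: D-fructose-derived Shi ketone (30 mol%), Oxone, K2CO3, Bu4NHSO4 (cat.), MeCN–dimethoxymethane–aq. borate buffer, 0 °C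
Reagents that add atoms: Oxone (potassium peroxymonosulfate) [K+].[O-]S(=O)(=O)OO
Why: Shi epoxidation of the only remaining olefin is catalyst-controlled and gives the (R)-configured terminal epoxide, the stereochemical source of C1.

Step 6
Reactants: 6 [(2S,3S)-3-{2-[(2R)-3,3-dimethyloxiran-2-yl]ethyl}-3-methyloxiran-2-yl]methanol
Product: 7 (2R,3S)-3-{2-[(2R)-3,3-dimethyloxiran-2-yl]ethyl}-3-methyloxirane-2-carbaldehyde
Conditions: TEMPO (cat.), PhI(OAc)2, CH2Cl2, rt
Reagents that add atoms: none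
Why: TEMPO/PhI(OAc)2 oxidation takes the primary alcohol to the α,β-epoxy aldehyde without touching the epoxides or the existing stereocentres.

Step 7
Reactants: 4 tert-butyl{[(2E,6E)-8-chloro-3,7-dimethylocta-2,6-dien-1-yl]oxy}dimethylsilane (1.5 equiv); 7 (2R,3S)-3-{2-[(2R)-3,3-dimethyloxiran-2-yl]ethyl}-3-methyloxirane-2-carbaldehyde
Product: 9 (1S,3E,7E)-9-[(tert-butyldimethylsilyl)oxy]-1-[(2S,3S)-3-{2-[(2R)-3,3-dimethyloxiran-2-yl]ethyl}-3-methyloxiran-2-yl]-3,7-dimethylnona-3,7-dien-1-ol, via allylbarium chloride 8 (not isolated)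
Conditions: Ba* (BaI2, 2 Li biphenylide, THF, rt), then 4, −78 °C, 20 min; then 7, −78 °C; aq. NH4Cl
Reagents that add atoms: none
Why: Yamamoto allylbarium addition is α-selective with retention of the E-olefin, so the C9–C10 bond forms without allylic transposition, and Felkin–Anh attack anti to the epoxide C–O bond gives the erythro (10S) alcohol (minor C10 epimer removed by chromatography).

Step 8
Reactants: 9 (1S,3E,7E)-9-[(tert-butyldimethylsilyl)oxy]-1-[(2S,3S)-3-{2-[(2R)-3,3-dimethyloxiran-2-yl]ethyl}-3-methyloxiran-2-yl]-3,7-dimethylnona-3,7-dien-1-ol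
Product: 10 O-tert-butyldimethylsilyl ether of 9 (bis-TBS ether; C10 S)
Conditions: TBSOTf, 2,6-lutidine, CH2Cl2, −78 °C
Reagents that add atoms: tert-butyldimethylsilyl triflate CC(C)(C)[Si](C)(C)OS(=O)(=O)C(F)(F)F
Why: Silylation of the hindered secondary alcohol installs the non-participating siloxy group that the later ring contraction needs (an acyloxy group would trap the C12 cation instead of letting C10 migrate).

Step 9
Reactants: 10 bis-TBS ether
Product: 11 (2E,6E,9S)-9-[(tert-butyldimethylsilyl)oxy]-9-[(2S,3S)-3-{2-[(2R)-3,3-dimethyloxiran-2-yl]ethyl}-3-methyloxiran-2-yl]-3,7-dimethylnona-2,6-dien-1-ol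
Conditions: NH4F, MeOH, rt
Reagents that add atoms: none
Why: Mild fluoride cleaves the unhindered primary allylic TBS ether much faster than the hindered secondary one and leaves both epoxides intact.

Step 10
Reactants: 11 (2E,6E,9S)-9-[(tert-butyldimethylsilyl)oxy]-9-[(2S,3S)-3-{2-[(2R)-3,3-dimethyloxiran-2-yl]ethyl}-3-methyloxiran-2-yl]-3,7-dimethylnona-2,6-dien-1-ol
Product: 12 tert-butyl{[(1S,3E,7E)-1-[(2S,3S)-3-{2-[(2R)-3,3-dimethyloxiran-2-yl]ethyl}-3-methyloxiran-2-yl]-3,7-dimethyl-9-(phenylsulfanyl)nona-3,7-dien-1-yl]oxy}dimethylsilane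
Conditions: PhSSPh, n-Bu3P, THF, 0 °C to rt
Reagents that add atoms: diphenyl disulfide c1ccc(cc1)SSc1ccccc1
Why: Hata thioetherification replaces the primary allylic hydroxyl by SPh through SN2 on the alkoxyphosphonium ion, with no allylic shift and no reaction at the epoxides.

Step 11
Reactants: 12 acyclic allylic sulfide bis-epoxide
Product: 15 O-[(1S,2R,3E,7E,10S,11S,12S)-10-[(tert-butyldimethylsilyl)oxy]-11,12-epoxy-2-(phenylsulfanyl)cembra-3,7-dien-15-yl] S-methyl carbonodithioate, via lithiated sulfide 13 (not isolated), via macrocyclic lithium alkoxide 14 (not isolated)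
Conditions: n-BuLi (1.1 equiv), DABCO, THF (0.003 M), −78 to −20 °C; then CS2, DMPU, 0 °C; then MeI
Reagents that add atoms: carbon disulfide S=C=S; iodomethane CI
Why: Itô–Kodama-type anionic macrocyclisation, in which the α-thio allyllithium (C2) opens the unhindered terminal epoxide at C1 by SN2 to close the 14-membered ring through the same tail-to-head C1–C2 bond that the cembrane cyclase forms (reversed polarity), inversion at the (R)-epoxide carbon sets C1 as S, the hindered 2,3-epoxy silyl ether is not attacked, C2 is expected mainly R from the staggered closure transition state (alkenyl arm anti to the oxido-isopropyl group, sulfur beside it on lithium), and the tertiary alkoxide is trapped in the same pot as its xanthate.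

Step 12
Reactants: 15 macrocyclic xanthate
Product: 16 (1S,2S,3E,7E,10S,11S,12S)-10-[(tert-butyldimethylsilyl)oxy]-11,12-epoxy-2-(phenylsulfanyl)cembra-3,7-diene
Conditions: Bu3SnH, Et3B (cat.), air, toluene, rt
Reagents that add atoms: none
Why: Barton–McCombie deoxygenation works because the thiocarbonyl reacts with Bu3Sn• far faster than the hindered trisubstituted allyl sulfide, and the tertiary C15 radical is reduced to the isopropyl group without touching C1 (any minor C2 epimer is separated here).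

Step 13
Reactants: 16 macrocyclic epoxy silyl ether
Product: 17 (1S,2S,3E,7E,10S,12S)-10-[(tert-butyldimethylsilyl)oxy]-2-(phenylsulfanyl)-10(11→12)-abeo-cembra-3,7-dien-11-al
Conditions: MABR (2.2 equiv, from Me3Al and 4-bromo-2,6-di-tert-butylphenol), CH2Cl2, −78 to −40 °C
Reagents that add atoms: none
Why: Proposed new method: ring-contracting variant of the Maruoka–Yamamoto rearrangement (closest known reaction: MABR-promoted rearrangement of acyclic erythro 2,3-epoxy silyl ethers to β-siloxy aldehydes, including geraniol-derived ones with a pendant olefin), in which the bulky Lewis acid opens the epoxide at tertiary C12 while the siloxy-bearing ring carbon C10 shifts from C11 to C12 anti to the leaving oxygen, so C12 forms with inversion (12S), C10 keeps its configuration, C11 becomes the aldehyde and the 14-membered ring contracts to 13 as in the proposed cationic epoxide rearrangement of the biosynthesis.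

Step 14
Reactants: 17 ring-contracted siloxy aldehyde
Product: 18 (1S,2S,3E,7E,10S,12S)-10-hydroxy-2-(phenylsulfanyl)-10(11→12)-abeo-cembra-3,7-dien-11-al
Conditions: HF·pyridine, THF, 0 °C to rt
Reagents that add atoms: none
Why: Acidic (non-basic) fluoride desilylation releases the β-hydroxy aldehyde without the retro-aldol cleavage a basic fluoride could cause, and the quaternary α-carbon rules out epimerisation or elimination.

Step 15
Reactants: 18 β-hydroxy aldehyde
Product: 19 (1S,2S,3E,7E,10S,12S)-11-oxo-2-(phenylsulfanyl)-10(11→12)-abeo-cembra-3,7-dien-10-yl acetate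
Conditions: Ac2O, pyridine, DMAP (cat.), CH2Cl2, rt
Reagents that add atoms: acetic anhydride CC(=O)OC(C)=O
Why: DMAP-catalysed acetylation of the only hydroxyl group, done before the tertiary allylic alcohol exists so that no selectivity question arises.

Step 16
Reactants: 19 acetoxy aldehyde sulfide
Product: 22 (1S,2E,4R,7E,10S,12S)-4-hydroxy-11-oxo-10(11→12)-abeo-cembra-2,7-dien-10-yl acetate [= (1S,2S,4E,8R,9E,11S)-1-formyl-8-hydroxy-1,4,8-trimethyl-11-(propan-2-yl)cyclotrideca-4,9-dien-2-yl acetate], via allylic sulfoxide 20 (not isolated), via allylic sulfenate 21 (not isolated)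
Conditions: mCPBA (1.0 equiv), CH2Cl2, −78 °C; then P(OMe)3, MeOH, rt
Reagents that add atoms: 3-chloroperbenzoic acid OOC(=O)c1cccc(Cl)c1
Why: Mislow–Evans rearrangement, in which chemoselective S-oxidation gives the allylic sulfoxide whose [2,3] shift through the envelope with H-2 inside (no A1,3 strain with the C4 methyl) delivers oxygen suprafacially from C2 to C4, forming the 2E olefin and the 4R tertiary alcohol once the phosphite cleaves the S–O bond.

## Compound list

1 | geraniol | CC(C)=CCC/C(C)=C/CO | starting material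
2 | geranyl tert-butyldimethylsilyl ether | CC(C)=CCC/C(C)=C/CO[Si](C)(C)C(C)(C)C | intermediate
3 | (2E,6E)-8-[(tert-butyldimethylsilyl)oxy]-2,6-dimethylocta-2,6-dien-1-ol | OC/C(C)=C/CC/C(C)=C/CO[Si](C)(C)C(C)(C)C | intermediate
4 | tert-butyl{[(2E,6E)-8-chloro-3,7-dimethylocta-2,6-dien-1-yl]oxy}dimethylsilane | ClC/C(C)=C/CC/C(C)=C/CO[Si](C)(C)C(C)(C)C | intermediate
5 | [(2S,3S)-3-methyl-3-(4-methylpent-3-en-1-yl)oxiran-2-yl]methanol | CC(C)=CCC[C@]1(C)O[C@H]1CO | intermediate
6 | [(2S,3S)-3-{2-[(2R)-3,3-dimethyloxiran-2-yl]ethyl}-3-methyloxiran-2-yl]methanol | CC1(C)O[C@@H]1CC[C@]2(C)O[C@H]2CO | intermediate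
7 | (2R,3S)-3-{2-[(2R)-3,3-dimethyloxiran-2-yl]ethyl}-3-methyloxirane-2-carbaldehyde | CC1(C)O[C@@H]1CC[C@]2(C)O[C@H]2C=O | intermediate
8 | [(2E,6E)-8-[(tert-butyldimethylsilyl)oxy]-2,6-dimethylocta-2,6-dien-1-yl]barium chloride | Cl[Ba]C/C(C)=C/CC/C(C)=C/CO[Si](C)(C)C(C)(C)C | intermediate
9 | (1S,3E,7E)-9-[(tert-butyldimethylsilyl)oxy]-1-[(2S,3S)-3-{2-[(2R)-3,3-dimethyloxiran-2-yl]ethyl}-3-methyloxiran-2-yl]-3,7-dimethylnona-3,7-dien-1-ol | CC(C)(C)[Si](C)(C)OC/C=C(C)/CC/C=C(C)/C[C@H](O)[C@@H]1O[C@@]1(C)CC[C@H]2OC2(C)C | intermediate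
10 | O-tert-butyldimethylsilyl ether of 9 (bis-TBS ether) | CC(C)(C)[Si](C)(C)OC/C=C(C)/CC/C=C(C)/C[C@H](O[Si](C)(C)C(C)(C)C)[C@@H]1O[C@@]1(C)CC[C@H]2OC2(C)C | intermediate
11 | (2E,6E,9S)-9-[(tert-butyldimethylsilyl)oxy]-9-[(2S,3S)-3-{2-[(2R)-3,3-dimethyloxiran-2-yl]ethyl}-3-methyloxiran-2-yl]-3,7-dimethylnona-2,6-dien-1-ol | OC/C=C(C)/CC/C=C(C)/C[C@H](O[Si](C)(C)C(C)(C)C)[C@@H]1O[C@@]1(C)CC[C@H]2OC2(C)C | intermediate
12 | tert-butyl{[(1S,3E,7E)-1-[(2S,3S)-3-{2-[(2R)-3,3-dimethyloxiran-2-yl]ethyl}-3-methyloxiran-2-yl]-3,7-dimethyl-9-(phenylsulfanyl)nona-3,7-dien-1-yl]oxy}dimethylsilane | c1ccccc1SC/C=C(C)/CC/C=C(C)/C[C@H](O[Si](C)(C)C(C)(C)C)[C@@H]2O[C@@]2(C)CC[C@H]3OC3(C)C | intermediate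
13 | α-lithio derivative of 12 (lithium on the carbon bearing SPh) | [Li]C(Sc1ccccc1)/C=C(C)/CC/C=C(C)/C[C@H](O[Si](C)(C)C(C)(C)C)[C@@H]2O[C@@]2(C)CC[C@H]3OC3(C)C | intermediate
14 | lithium (1S,2R,3E,7E,10S,11S,12S)-10-[(tert-butyldimethylsilyl)oxy]-11,12-epoxy-2-(phenylsulfanyl)cembra-3,7-dien-15-olate | c3ccccc3S[C@@H]1/C=C(C)/CC/C=C(C)/C[C@H](O[Si](C)(C)C(C)(C)C)[C@@H]2O[C@@]2(C)CC[C@H]1C(C)(C)O[Li] | intermediate
15 | O-[(1S,2R,3E,7E,10S,11S,12S)-10-[(tert-butyldimethylsilyl)oxy]-11,12-epoxy-2-(phenylsulfanyl)cembra-3,7-dien-15-yl] S-methyl carbonodithioate | c3ccccc3S[C@@H]1/C=C(C)/CC/C=C(C)/C[C@H](O[Si](C)(C)C(C)(C)C)[C@@H]2O[C@@]2(C)CC[C@H]1C(C)(C)OC(=S)SC | intermediate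
16 | (1S,2S,3E,7E,10S,11S,12S)-10-[(tert-butyldimethylsilyl)oxy]-11,12-epoxy-2-(phenylsulfanyl)cembra-3,7-diene | c3ccccc3S[C@@H]1/C=C(C)/CC/C=C(C)/C[C@H](O[Si](C)(C)C(C)(C)C)[C@@H]2O[C@@]2(C)CC[C@H]1C(C)C | intermediate
17 | (1S,2S,3E,7E,10S,12S)-10-[(tert-butyldimethylsilyl)oxy]-2-(phenylsulfanyl)-10(11→12)-abeo-cembra-3,7-dien-11-al | c3ccccc3S[C@@H]1/C=C(C)/CC/C=C(C)/C[C@H](O[Si](C)(C)C(C)(C)C)[C@@](C)(C=O)CC[C@H]1C(C)C | intermediate
18 | (1S,2S,3E,7E,10S,12S)-10-hydroxy-2-(phenylsulfanyl)-10(11→12)-abeo-cembra-3,7-dien-11-al | c3ccccc3S[C@@H]1/C=C(C)/CC/C=C(C)/C[C@H](O)[C@@](C)(C=O)CC[C@H]1C(C)C | intermediate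
19 | (1S,2S,3E,7E,10S,12S)-11-oxo-2-(phenylsulfanyl)-10(11→12)-abeo-cembra-3,7-dien-10-yl acetate | c3ccccc3S[C@@H]1/C=C(C)/CC/C=C(C)/C[C@H](OC(C)=O)[C@@](C)(C=O)CC[C@H]1C(C)C | intermediate
20 | S-oxide of 19 (2-phenylsulfinyl; both sulfur epimers) | O=S(c3ccccc3)[C@@H]1/C=C(C)/CC/C=C(C)/C[C@H](OC(C)=O)[C@@](C)(C=O)CC[C@H]1C(C)C | intermediate
21 | (1S,2E,4R,7E,10S,12S)-11-oxo-4-[(phenylsulfanyl)oxy]-10(11→12)-abeo-cembra-2,7-dien-10-yl acetate | CC(=O)O[C@H]1C/C(C)=C/CC[C@@](C)(OSc2ccccc2)/C=C/[C@H](C(C)C)CC[C@]1(C)C=O | intermediate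
22 | (1S,2E,4R,7E,10S,12S)-4-hydroxy-11-oxo-10(11→12)-abeo-cembra-2,7-dien-10-yl acetate (CNP0106239.1) | CC(=O)O[C@H]1C/C(C)=C/CC[C@@](C)(O)/C=C/[C@H](C(C)C)CC[C@]1(C)C=O | target

## Step count and weak points

Total step count: 16. Longest linear sequence: 13 steps (1, 2, 3, 7–16; the other branch 4, 5, 6, 7–16 is equally long).

The three steps most likely to fail are 13, 11 and 7.

For step 13, the contraction is unprecedented in a macrocycle, and the thioether could compete for the aluminium reagent or the C12 cation. The fallback sets out from 16 and comes back at 22; it trades sulfur for the C4 oxygen first, so the contraction runs on a sulfur-free bis-silyl ether. Compound 16 is put through the oxidation/[2,3]-shift/thiophile protocol of step 16 (mCPBA, −78 °C; then P(OMe)3, MeOH) to give (1S,2E,4R,7E,10S,11S,12S)-10-[(tert-butyldimethylsilyl)oxy]-11,12-epoxycembra-2,7-dien-4-ol F1. TESOTf/2,6-lutidine at −78 °C caps the tertiary allylic alcohol as the 4-O-triethylsilyl ether F2. MABR then contracts the ring to (1S,2E,4R,7E,10S,12S)-10-[(tert-butyldimethylsilyl)oxy]-4-[(triethylsilyl)oxy]-10(11→12)-abeo-cembra-2,7-dien-11-al F3. HF·pyridine removes both silyl groups to give (1S,2E,4R,7E,10S,12S)-4,10-dihydroxy-10(11→12)-abeo-cembra-2,7-dien-11-al F4. Ac2O/pyridine at 0 °C acetylates only the secondary C10 hydroxyl and gives 22.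

For step 11, the risks are a sluggish or unselective closure by the α-thio anion, a wrong C2 ratio, and the later exposure of the allyl sulfide to tin radicals. The fallback sets out from 12 and comes back at 22; it changes the carbanion to Evans' α-sulfinyl allyl anion, so ring closure and oxygen transposition are fused and sulfur is gone before the radical step. Compound 12 is oxidised (mCPBA, 1 equiv, −78 °C) to the acyclic allylic sulfoxide F5. LDA (THF, high dilution, −78 to −20 °C) closes the ring onto the terminal epoxide and CS2/MeI trapping gives the macrocyclic 2-phenylsulfinyl xanthate F6. P(OMe)3 in MeOH converts it to O-[(1R,2E,4R,7E,10S,11S,12S)-10-[(tert-butyldimethylsilyl)oxy]-11,12-epoxy-4-hydroxycembra-2,7-dien-15-yl] S-methyl carbonodithioate F7. Bu3SnH/Et3B then gives the epoxy silyl ether alcohol F1, which goes on through the triethylsilyl ether F2, the contracted aldehyde F3 and the diol aldehyde F4 to 22 exactly as in the fallback above.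

For step 7, the C10 ratio may be poor if barium chelation overrides Felkin–Anh control. The fallback sets out from 9 (as the C10 epimer mixture) and comes back at 9; it sets C10 by ketone reduction instead of by aldehyde addition. Dess–Martin oxidation gives the α,β-epoxy ketone (3E,7E)-9-[(tert-butyldimethylsilyl)oxy]-1-[(2R,3S)-3-{2-[(2R)-3,3-dimethyloxiran-2-yl]ethyl}-3-methyloxiran-2-yl]-3,7-dimethylnona-3,7-dien-1-one F8. Zn(BH4)2 (Et2O, −20 °C; chelation-controlled, erythro-selective for α,β-epoxy ketones) returns the (10S) alcohol 9.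

Further compounds
F1 | step 13 | (1S,2E,4R,7E,10S,11S,12S)-10-[(tert-butyldimethylsilyl)oxy]-11,12-epoxycembra-2,7-dien-4-ol | CC(C)(C)[Si](C)(C)O[C@H]1C/C(C)=C/CC[C@@](C)(O)/C=C/[C@H](C(C)C)CC[C@]2(C)O[C@@H]12
F2 | step 13 | 4-O-triethylsilyl ether of F1 | CC(C)(C)[Si](C)(C)O[C@H]1C/C(C)=C/CC[C@@](C)(O[Si](CC)(CC)CC)/C=C/[C@H](C(C)C)CC[C@]2(C)O[C@@H]12
F3 | step 13 | (1S,2E,4R,7E,10S,12S)-10-[(tert-butyldimethylsilyl)oxy]-4-[(triethylsilyl)oxy]-10(11→12)-abeo-cembra-2,7-dien-11-al | CC(C)(C)[Si](C)(C)O[C@H]1C/C(C)=C/CC[C@@](C)(O[Si](CC)(CC)CC)/C=C/[C@H](C(C)C)CC[C@]1(C)C=O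
F4 | step 13 | (1S,2E,4R,7E,10S,12S)-4,10-dihydroxy-10(11→12)-abeo-cembra-2,7-dien-11-al | O[C@H]1C/C(C)=C/CC[C@@](C)(O)/C=C/[C@H](C(C)C)CC[C@]1(C)C=O
F5 | step 11 | S-oxide of 12 (acyclic allylic phenyl sulfoxide; both sulfur epimers) | O=S(c1ccccc1)C/C=C(C)/CC/C=C(C)/C[C@H](O[Si](C)(C)C(C)(C)C)[C@@H]2O[C@@]2(C)CC[C@H]3OC3(C)C
F6 | step 11 | S-oxide of 15 (macrocyclic 2-phenylsulfinyl xanthate; both sulfur epimers) | O=S(c3ccccc3)[C@@H]1/C=C(C)/CC/C=C(C)/C[C@H](O[Si](C)(C)C(C)(C)C)[C@@H]2O[C@@]2(C)CC[C@H]1C(C)(C)OC(=S)SC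
F7 | step 11 | O-[(1R,2E,4R,7E,10S,11S,12S)-10-[(tert-butyldimethylsilyl)oxy]-11,12-epoxy-4-hydroxycembra-2,7-dien-15-yl] S-methyl carbonodithioate | CC(C)(C)[Si](C)(C)O[C@H]1C/C(C)=C/CC[C@@](C)(O)/C=C/[C@H](C(C)(C)OC(=S)SC)CC[C@]2(C)O[C@@H]12
F8 | step 7 | (3E,7E)-9-[(tert-butyldimethylsilyl)oxy]-1-[(2R,3S)-3-{2-[(2R)-3,3-dimethyloxiran-2-yl]ethyl}-3-methyloxiran-2-yl]-3,7-dimethylnona-3,7-dien-1-one | CC(C)(C)[Si](C)(C)OC/C=C(C)/CC/C=C(C)/CC(=O)[C@@H]1O[C@@]1(C)CC[C@H]2OC2(C)C
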